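The route rests on cutting ring B, the benzo-fused cyclohexane, at two bonds: benzylic CH to lactone α-CH, and benzylic CMe2 carbon to the methyl-bearing quaternary carbon. Around this ring the benzylic H, the α-H and the quaternary methyl group sit on one face, the imprint of an endo Diels–Alder union of a dienol of the ortho-xylylene type with a 2-methylmaleic acid derivative. The precursor, reached from 4-ethylphenol through a Claisen rearrangement, is 1-{2-[(E)-but-2-enyl]-4-ethylphenyl}ethanone; irradiated with citraconic anhydride under a chiral titanium template, its photoenol closes ring B, forms both bonds and fixes the three ring-B stereocentres in one operation.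

Key step: step 5

Assumption: the sense of induction of a TADDOL–titanium template with an anhydride dienophile cannot be predicted with certainty; the (R,R)-ligand is written, and its mirror image is taken instead if the first run delivers the antipode of the key-step adduct.

Step 1
Reactants: 1 4-ethylphenol; 2 but-3-en-2-ol (racemic)
Product: 3 1-(but-3-en-2-yloxy)-4-ethylbenzene (racemic)
Conditions: PPh3, DIAD, THF, 0 °C → rt
Reagents that add atoms: none
Why: Mitsunobu etherification, in which the phenol displaces the phosphonium-activated secondary allylic alcohol by SN2 at the carbinol carbon, gives the branched α-methylallyl ether that a [3,3] shift turns into a linear crotyl group; its single stereocentre is racemic and is erased in step 2.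

Step 2
Reactants: 3 1-(but-3-en-2-yloxy)-4-ethylbenzene
Product: 4 2-[(2E)-but-2-en-1-yl]-4-ethylphenol
Conditions: PhNEt2, 190 °C (sealed tube)
Reagents that add atoms: none
Why: Aromatic Claisen rearrangement ([3,3]-sigmatropic shift, then enolisation) can give only one regioisomer because the para position carries the ethyl group and the two ortho positions are equivalent, and the chair transition state with the methyl group pseudo-equatorial should give the E-alkene.

Step 3
Reactants: 4 2-[(2E)-but-2-en-1-yl]-4-ethylphenol
Product: 5 2-[(2E)-but-2-en-1-yl]-4-ethylphenyl trifluoromethanesulfonate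
Conditions: Tf2O, pyridine, CH2Cl2, 0 °C
Reagents that add atoms: triflic anhydride, O=S(=O)(OS(=O)(=O)C(F)(F)F)C(F)(F)F
Why: O-Sulfonylation of the phenol turns the hydroxyl into a pseudohalide for cross-coupling, and the alkene and the ethyl group are inert to these conditions.

Step 4
Reactants: 5 2-[(2E)-but-2-en-1-yl]-4-ethylphenyl trifluoromethanesulfonate; 6 tributyl(1-ethoxyethenyl)stannane
Product: 8 1-{2-[(2E)-but-2-en-1-yl]-4-ethylphenyl}ethan-1-one, via enol ether 7 (not isolated)
Conditions: Pd(PPh3)4 (5 mol %), LiCl, 1,4-dioxane, 100 °C; then 2 M HCl, THF, rt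
Reagents that add atoms: water, O
Why: Stille coupling of the aryl triflate with an α-alkoxyvinyl stannane as acetyl anion equivalent (LiCl enables transmetallation of the triflate-derived palladium species), then acid hydrolysis of enol ether 7, places the acetyl group exactly on the former phenol carbon, and since no palladium hydride arises the skipped E-alkene should not move into conjugation.

Step 5
Reactants: 8 1-{2-[(2E)-but-2-en-1-yl]-4-ethylphenyl}ethan-1-one; 9 citraconic anhydride
Product: 11 (3aR,4S,9S,9aR)-7-ethyl-4-hydroxy-3a,4-dimethyl-9-[(1E)-prop-1-en-1-yl]-3a,4,9,9a-tetrahydronaphtho[2,3-c]furan-1,3-dione, via E-photoenol 10 (not isolated)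
Conditions: (R,R)-TADDOL [(4R,5R)-2,2-dimethyl-α,α,α′,α′-tetraphenyl-1,3-dioxolane-4,5-dimethanol, 1.2 equiv], Ti(OiPr)4 (1.1 equiv), PhMe, rt, iPrOH removed in vacuo; then 8, 9 (3 equiv), PhMe, hν (365 nm LED), −20 °C; cold aqueous tartaric acid work-up
Reagents that add atoms: none
Why: Proposed new method: the n–π* excited ketone abstracts a benzylic and allylic hydrogen from the crotyl CH2, and the 1,4-biradical collapses to the E-configured hydroxy-ortho-quinodimethane 10, which is expected to bind as a dienolate to the TADDOL-bearing tetravalent titanium while the same metal coordinates a carbonyl oxygen of the anhydride. The closest known reactions are the titanium alkoxide/TADDOL-templated photoenolisation/Diels–Alder reaction of ortho-alkyl aryl carbonyl compounds with enones and the metal-free endo addition of photoenols to maleic-type anhydrides, so only the pairing of the chiral template with an anhydride is new. Ring B closes by an asynchronous, suprafacial [4+2] cycloaddition in which the bond from the benzylic CH terminus to the unsubstituted olefinic carbon of 9 leads and the bond from the carbinol carbon to the methyl-bearing carbon follows, with rearomatisation as driving force. The benzylic stereocentre follows from the outward propenyl group of the dienol combined with endo approach, the two ring-fusion centres from the cis geometry of the cyclic dienophile, the carbinol centre from the outward hydroxyl of the E-enol, and the absolute sense from the TADDOL ligand, which blocks one face of the titanium-bound dienol. The step needs regio-, endo- and face selectivity: the first rests on the larger HOMO coefficient at the diene carbon remote from oxygen and the lower hindrance of the unsubstituted anhydride carbon, the second on tethering of the anhydride carbonyl under the diene by titanium, the third on the ligand. Isopropanol is stripped off before irradiation and 9 is used in excess so that alkoxide transfer to the anhydride should not exhaust the template.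

Step 6
Reactants: 11 hydroxy anhydride
Product: 13 (3aS,4S,9S,9aR)-7-ethyl-4-hydroxy-3a,4-dimethyl-9-[(1E)-prop-1-en-1-yl]-3a,4,9,9a-tetrahydronaphtho[2,3-c]furan-1(3H)-one, via sodium hydroxy carboxylate 12 (not isolated)
Conditions: NaBH4, THF, 0 °C → rt; then 1 M HCl, 0 °C
Reagents that add atoms: none
Why: In the NaBH4 reduction of unsymmetrical succinic-type anhydrides hydride attacks the carbonyl flanked by the more substituted α-carbon, here the one on the quaternary methyl carbon, the aldehyde carboxylate formed is reduced further to 12, and acidification closes the γ-lactone without touching any stereocentre.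

Step 7
Reactants: 13 hydroxy lactone
Product: 15 (3aR,9S,9aR)-7-ethyl-3a,4,4-trimethyl-9-[(1E)-prop-1-en-1-yl]-3a,4,9,9a-tetrahydronaphtho[2,3-c]furan-1(3H)-one, via tertiary benzylic chloride 14 (not isolated)
Conditions: HCl (4 M in dioxane), CH2Cl2, 0 °C, evaporate; then Me2TiCl2 (from Me2Zn and TiCl4), CH2Cl2, −40 → 0 °C
Reagents that add atoms: dimethyltitanium dichloride, C[Ti](C)(Cl)Cl (its methyl groups come from dimethylzinc, C[Zn]C); hydrogen chloride, Cl (chlorine only in intermediate 14)
Why: SN1 methylation of a tertiary benzylic chloride with a methyltitanium chloride: HCl converts the easily ionised tertiary benzylic alcohol into chloride 14, the titanium Lewis acid re-ionises it and transfers methyl to the cation far faster than it adds to a lactone, which creates the CMe2 carbon beside the quaternary centre and removes the carbinol stereocentre that the target does not contain.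

Step 8
Reactants: 15 gem-dimethyl lactone
Product: 16 (3aR,9S,9aR)-7-ethyl-3a,4,4-trimethyl-9-[(2R,3R)-3-methyloxiran-2-yl]-3a,4,9,9a-tetrahydronaphtho[2,3-c]furan-1(3H)-one
Conditions: D-fructose-derived Shi ketone (1,2:4,5-di-O-isopropylidene-β-D-erythro-2,3-hexodiulo-2,6-pyranose, 0.3 equiv), KHSO5 (Oxone), K2CO3 (aq., pH ≈ 10.5), Bu4NHSO4, MeCN/CH2(OMe)2, 0 °C
Reagents that add atoms: potassium peroxymonosulfate, [K+].[O-]S(=O)(=O)OO
Why: Shi epoxidation, in which the chiral dioxirane formed from the ketone and KHSO5 transfers oxygen through a spiro transition state that turns trans-1,2-disubstituted alkenes into (R,R)-oxiranes with the D-fructose catalyst, should set the (2R,3R) epoxide under reagent control, overriding the weak bias of the neighbouring benzylic centre, while the hindered lactone survives the cold carbonate buffer.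

Step 9
Reactants: 16 epoxy lactone
Product: 18 (1S,3aR,4R,9bS)-8-ethyl-1-[(1R)-1-hydroxyethyl]-4-(hydroxymethyl)-4,5,5-trimethyl-3a,4,5,9b-tetrahydronaphtho[1,2-c]furan-3(1H)-one, via sodium epoxy hydroxy carboxylate 17 (not isolated)
Conditions: NaOH (1.5 equiv), THF/H2O, rt; then NaH2PO4 to pH 6–7, 40 °C
Reagents that add atoms: sodium hydroxide, [Na+].[OH-] (its oxygen ends in the carboxyl group)
Why: Saponification followed by intramolecular SN2 opening of the epoxide (5-exo-tet lactonisation): the epoxy carboxylate 17 persists in base, whereas near neutral pH a γ,δ-epoxy acid closes spontaneously to the γ-lactone with inversion at the attacked carbon, which sets the oxygenated CH as S with its side chain cis to both ring-B bonds of the new lactone, while re-closure of the old lactone needs stronger acid and any 16 that does re-form can be recycled.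

Step 10
Reactants: 18 diol lactone
Product: 19 (1S,3aR,4R,9bS)-1-acetyl-8-ethyl-4,5,5-trimethyl-3-oxo-1,3,3a,4,5,9b-hexahydronaphtho[1,2-c]furan-4-carbaldehyde
Conditions: Dess–Martin periodinane, CH2Cl2, rt
Reagents that add atoms: none
Why: Dess–Martin oxidation converts the secondary and the neopentyl primary alcohol into methyl ketone and aldehyde under neutral conditions that leave the α-acyloxy ketone centre and the lactone untouched, and the aldehyde has no α-hydrogen.

Step 11
Reactants: 19 keto aldehyde
Product: 21 didebromo-salimabromide (tetracyclic cycloheptenone lactone), via aldol adduct 20 (not isolated)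
Conditions: DBU, PhMe, 60 °C
Reagents that add atoms: none
Why: Intramolecular aldol condensation, in which the methyl ketone enolises at CH3 and adds to the non-enolisable aldehyde held 1,3-diaxial to it on ring B (7-(enolexo)-exo-trig closure) before E1cB loss of water gives the conjugated cycloheptenone, also corrects any epimer at the oxygenated CH, since that centre equilibrates through its enolate and only the cis epimer can reach the aldehyde.

Step 12
Reactants: 21 didebromo-salimabromide
Product: 23 salimabromide, via monobromide 22 (not isolated)
Conditions: Br2 (2.2 equiv), AgOCOCF3 (2.2 equiv), CF3CO2H, 0 °C → rt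
Reagents that add atoms: bromine, BrBr
Why: Electrophilic aromatic bromination with trifluoroacetyl hypobromite generated from Br2 and AgOCOCF3 should take both positions ortho to the ethyl group, each activated by two alkyl substituents, while the third aromatic CH is shielded by the adjacent CMe2 carbon and the protonated enone, whose α-hydrogens are vinylic or at a bridgehead, resists bromine.

Compound list
1 | 4-ethylphenol | CCc1ccc(O)cc1 | starting material
2 | but-3-en-2-ol (racemic) | CC(O)C=C | starting material
3 | 1-(but-3-en-2-yloxy)-4-ethylbenzene (racemic) | CCc1ccc(OC(C)C=C)cc1 | intermediate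
4 | 2-[(2E)-but-2-en-1-yl]-4-ethylphenol | CCc1ccc(O)c(C/C=C/C)c1 | intermediate
5 | 2-[(2E)-but-2-en-1-yl]-4-ethylphenyl trifluoromethanesulfonate | CCc1ccc(OS(=O)(=O)C(F)(F)F)c(C/C=C/C)c1 | intermediate
6 | tributyl(1-ethoxyethenyl)stannane | CCCC[Sn](CCCC)(CCCC)C(=C)OCC | starting material
7 | 2-[(2E)-but-2-en-1-yl]-1-(1-ethoxyethenyl)-4-ethylbenzene (enol ether, not isolated) | CCOC(=C)c1ccc(CC)cc1C/C=C/C | intermediate
8 | 1-{2-[(2E)-but-2-en-1-yl]-4-ethylphenyl}ethan-1-one | CCc1ccc(C(C)=O)c(C/C=C/C)c1 | intermediate
9 | citraconic anhydride (3-methylfuran-2,5-dione) | CC1=CC(=O)OC1=O | starting material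
10 | E-photoenol, (1E)-1-{(6E)-6-[(2E)-but-2-en-1-ylidene]-4-ethylcyclohexa-2,4-dien-1-ylidene}ethan-1-ol (hydroxyl and propenyl group pointing outward; not isolated) | CCC1=C/C(=C\C=C\C)/C(=C(\C)O)C=C1 | intermediate
11 | (3aR,4S,9S,9aR)-7-ethyl-4-hydroxy-3a,4-dimethyl-9-[(1E)-prop-1-en-1-yl]-3a,4,9,9a-tetrahydronaphtho[2,3-c]furan-1,3-dione (propenyl, both anhydride carbonyls and hydroxyl on one face of ring B) | CCc1ccc2c(c1)[C@@H](/C=C/C)[C@H]1C(=O)OC(=O)[C@@]1(C)[C@@]2(C)O | intermediate
12 | sodium salt of the ring-opened hydroxy acid of 13: sodium 7-ethyl-4-hydroxy-3-(hydroxymethyl)-3,4-dimethyl-1-[(1E)-prop-1-en-1-yl]-1,2,3,4-tetrahydronaphthalene-2-carboxylate, stereocentres as in 11 (not isolated) | CCc1ccc2c(c1)[C@@H](/C=C/C)[C@@H](C(=O)[O-])[C@@](C)(CO)[C@@]2(C)O.[Na+] | intermediate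
13 | (3aS,4S,9S,9aR)-7-ethyl-4-hydroxy-3a,4-dimethyl-9-[(1E)-prop-1-en-1-yl]-3a,4,9,9a-tetrahydronaphtho[2,3-c]furan-1(3H)-one (lactone CH2 on the quaternary carbon) | CCc1ccc2c(c1)[C@@H](/C=C/C)[C@H]1C(=O)OC[C@@]1(C)[C@@]2(C)O | intermediate
14 | tertiary benzylic chloride, the 4-chloro analogue of 13, either configuration at the chlorinated carbon (not isolated) | CCc1ccc2c(c1)[C@@H](/C=C/C)[C@H]1C(=O)OC[C@@]1(C)C2(C)Cl | intermediate
15 | (3aR,9S,9aR)-7-ethyl-3a,4,4-trimethyl-9-[(1E)-prop-1-en-1-yl]-3a,4,9,9a-tetrahydronaphtho[2,3-c]furan-1(3H)-one | CCc1ccc2c(c1)[C@@H](/C=C/C)[C@H]1C(=O)OC[C@@]1(C)C2(C)C | intermediate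
16 | (3aR,9S,9aR)-7-ethyl-3a,4,4-trimethyl-9-[(2R,3R)-3-methyloxiran-2-yl]-3a,4,9,9a-tetrahydronaphtho[2,3-c]furan-1(3H)-one | CCc1ccc2c(c1)[C@@H]([C@H]3O[C@@H]3C)[C@H]1C(=O)OC[C@@]1(C)C2(C)C | intermediate
17 | sodium salt of the ring-opened hydroxy acid of 16, stereocentres as in 16 (not isolated) | CCc1ccc2c(c1)[C@@H]([C@H]3O[C@@H]3C)[C@@H](C(=O)[O-])[C@@](C)(CO)C2(C)C.[Na+] | intermediate
18 | (1S,3aR,4R,9bS)-8-ethyl-1-[(1R)-1-hydroxyethyl]-4-(hydroxymethyl)-4,5,5-trimethyl-3a,4,5,9b-tetrahydronaphtho[1,2-c]furan-3(1H)-one | CCc1ccc2c(c1)[C@H]1[C@@H]([C@@H](C)O)OC(=O)[C@H]1[C@@](C)(CO)C2(C)C | intermediate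
19 | (1S,3aR,4R,9bS)-1-acetyl-8-ethyl-4,5,5-trimethyl-3-oxo-1,3,3a,4,5,9b-hexahydronaphtho[1,2-c]furan-4-carbaldehyde | CCc1ccc2c(c1)[C@H]1[C@@H](C(C)=O)OC(=O)[C@H]1[C@@](C)(C=O)C2(C)C | intermediate
20 | aldol adduct: β-hydroxy ketone with the seven-membered ring closed, carbinol configuration not defined (not isolated) | CCc1ccc2c(c1)[C@H]1[C@@H]3OC(=O)[C@H]1[C@@](C)(C(O)CC3=O)C2(C)C | intermediate
21 | didebromo-salimabromide: tetracyclic lactone enone; benzylic CH S, oxygenated bridgehead CH S, lactone α-CH R, quaternary methyl carbon R | CCc1ccc2c(c1)[C@H]1[C@@H]3OC(=O)[C@H]1[C@@](C)(C=CC3=O)C2(C)C | intermediate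
22 | monobromide: 21 brominated at the aromatic carbon ortho to ethyl and para to the benzylic CH carbon (not isolated) | CCc1c(Br)cc2c(c1)[C@H]1[C@@H]3OC(=O)[C@H]1[C@@](C)(C=CC3=O)C2(C)C | intermediate
23 | salimabromide (both aromatic positions ortho to ethyl brominated; stereocentres as in 21) | CCc1c(Br)cc2c(c1Br)[C@H]1[C@@H]3OC(=O)[C@H]1[C@@](C)(C=CC3=O)C2(C)C | target

Total step count: 12. Longest linear sequence: 12 steps (1 → 23).

Steps most likely to fail

1. Step 5 (carries the label "Proposed new method:"). Isopropoxide may be transferred from titanium to the anhydride, the acyl group may migrate onto the titanium-bound tertiary alkoxide of the adduct, or the ligand may discriminate the dienol faces poorly. The fallback uses known chemistry only and sets out from 8 and 9. They are irradiated at 365 nm in toluene without any metal, the established endo capture of a ketone photoenol by a maleic-type anhydride. This should give 11 as a racemate, that is, together with its mirror image, ent-hydroxy anhydride F1. NaBH4 reduction as in step 6 then leads through ent-sodium hydroxy carboxylate F2 to ent-hydroxy lactone F3 alongside 13. Preparative HPLC on a polysaccharide chiral stationary phase removes F3, and the route is rejoined at 13.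

2. Step 6. Hydride may be delivered to the less hindered carbonyl, or the acyl group may shift to the neighbouring tertiary hydroxyl before reduction. The fallback sets out from 11 and uses the opposite, sterically governed selectivity of alcoholysis. MeOH with Et3N at rt should open the anhydride at the carbonyl on the CH carbon to give half ester F4, whose free acid sits on the quaternary carbon. BH3·SMe2 in THF reduces only this acid to hydroxy ester F5, which lactonises with loss of methanol (TsOH cat., PhMe, 50 °C). The route is rejoined at 13.

3. Step 9. The primary hydroxyl may re-close the original lactone faster than the acid opens the epoxide, or the acyl group may wander between the hydroxyls. The fallback sets out from 16 and masks the primary oxygen before the acid is released. After saponification to 17 as in step 9, both oxygens are silylated (TBSCl, imidazole, DMF) to bis-silyl epoxide F6. Aqueous AcOH/THF cleaves only the silyl ester, and the freed acid opens the epoxide to silyl ether lactone F7. HF·pyridine in THF removes the silyl group, and the route is rejoined at 18.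

Further compounds
F1 | step 5 | ent-hydroxy anhydride, mirror image of 11 | CCc1ccc2c(c1)[C@H](/C=C/C)[C@@H]1C(=O)OC(=O)[C@]1(C)[C@]2(C)O
F2 | step 5 | ent-sodium hydroxy carboxylate, mirror image of 12 (not isolated) | CCc1ccc2c(c1)[C@H](/C=C/C)[C@H](C(=O)[O-])[C@](C)(CO)[C@]2(C)O.[Na+]
F3 | step 5 | ent-hydroxy lactone, mirror image of 13 | CCc1ccc2c(c1)[C@H](/C=C/C)[C@@H]1C(=O)OC[C@]1(C)[C@]2(C)O
F4 | step 6 | half ester: methyl ester on the CH carbon, free acid on the quaternary carbon, stereocentres as in 11 | CCc1ccc2c(c1)[C@@H](/C=C/C)[C@@H](C(=O)OC)[C@@](C)(C(=O)O)[C@@]2(C)O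
F5 | step 6 | hydroxy ester: F4 with the acid reduced to CH2OH (not isolated) | CCc1ccc2c(c1)[C@@H](/C=C/C)[C@@H](C(=O)OC)[C@@](C)(CO)[C@@]2(C)O
F6 | step 9 | bis-silyl epoxide: tert-butyldimethylsilyl ester and tert-butyldimethylsilyl ether of the acid of 17 (not isolated) | CCc1ccc2c(c1)[C@@H]([C@H]3O[C@@H]3C)[C@@H](C(=O)O[Si](C)(C)C(C)(C)C)[C@@](C)(CO[Si](C)(C)C(C)(C)C)C2(C)C
F7 | step 9 | silyl ether lactone: 18 with its primary hydroxyl as tert-butyldimethylsilyl ether | CCc1ccc2c(c1)[C@H]1[C@@H]([C@@H](C)O)OC(=O)[C@H]1[C@@](C)(CO[Si](C)(C)C(C)(C)C)C2(C)C
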